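I counted turnovers.

in all of them: starting material 0.60 M
- violet: partner 0.78 M; protic impurity 0.030 M; precatalyst 0.15 mM; run made earlier
- flask: partner 0.780 M; protic impurity 0.0300 M; precatalyst 0.31 mM; time 15 h

- violet (time / h: target / %, starting material / %): 0.333: 0, 100.0; 0.833: 0.3, 100.1; 2.00: 2.0, 97.6; 5.00: 11.2, 89.4

(standard deviation of a reading: 0.3 percentage points)

- the analysis behind the earlier runs scatters by 0.3 percentage points, standard deviation
- on the list of suspects stand: starting material + free catalyst <-> catalyst intermediate A; partner + catalyst intermediate A -> catalyst intermediate B; catalyst intermediate B <-> released group + catalyst intermediate C; catalyst intermediate C -> free catalyst + target; partner + protic impurity -> quenched reagent; partner + precatalyst -> free catalyst + spent reagent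
- the reaction counts as stopped when no species that holds the starting material changes by six tenths of a point or more over the second half of the time
- no earlier run changes the charge of precatalyst; that part of a forecast is a guess

* which holds at 15 h: what has brought the reaction to rest, or that it has not come to rest (the partner has run out first / forward and back rates have come level / no working catalyst is left / it is still moving / all of the starting material has reacted)
* how much target there is at 15 h, in percent of the starting material charged

In the violet run, target rose from 2.0% at 2.00 h to 11.2% at 5.00 h, a factor of 5.60 against 6.25 for the time squared. The last violet reading, at 5.00 h, gave me 475 for what I called the turnover count: the logarithm of one over the unconverted fraction, divided by the precatalyst's fraction of the starting material. At low conversion, this counts turnovers per charged catalyst.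

I assumed that this count, growing with the time squared, carried over to the flask, whose precatalyst fraction was 0.0517%, though that was a guess. My curve started with zero slope and was steepest at 7.14 h, at 39.3% target. Partner net of impurity stood at 1.25 per starting material, more than one, so starting material was the limiting reagent and the level was the whole charge. At 15 h my curve reached 89.0% and was still climbing.

The forecast said it is still moving, with 78% target, between 58% and 96%. It stood below my figure, noting that “activation levelling off would lower it further”.

At 15 h the flask gave 68.8% target, and it is still moving.

    starting material + free catalyst ⇌ catalyst intermediate A (K = 0.670 M⁻¹, k = 13000 M⁻¹ h⁻¹)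
    partner + catalyst intermediate A → catalyst intermediate B (k = 2600 M⁻¹ h⁻¹)
    catalyst intermediate B ⇌ released group + catalyst intermediate C (K = 0.600 M, k = 2000 h⁻¹)
    catalyst intermediate C → free catalyst + target (k = 430 h⁻¹)
    partner + protic impurity → quenched reagent (k = 100 M⁻¹ h⁻¹)
    partner + precatalyst → free catalyst + spent reagent (k = 0.330 M⁻¹ h⁻¹)

Reckoned from this result, the flask's turnover count, brought back by the time squared to 5.00 h, was 250, about half the violet reading of 475. I carried this lower value to a neighbouring flask, the same in all but its precatalyst, charged at 7.7 × 10⁻⁵ M, a fraction of 0.0128%. The reckoning gave 25.1% target at 15 h, and that neighbouring flask held 25.5%.

The numbers in the tables were computed from invented constants; scatter was added.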